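The runs were generated by integration with constants of no real substance; noise was put on by code.

Watch the ratio. Let r be isomer of the product over target at a given moment.

common to all: substrate 0.050 M

|  | catalyst | remark | time |
|---|---|---|---|
| Thursday's | 7 mM | run made earlier |  |
| Wednesday's | 11 mM | run made earlier |  |
| flask | 5.0 mM |  | 40 h |

| run | time / h | isomer of the product / % | target / % |
|---|---|---|---|
| Thursday's | 3.00 | 0.1 | 8.8 |
| Thursday's | 5.00 | 1.4 | 13.0 |
| Thursday's | 8.00 | 1.0 | 18.1 |
| Thursday's | 12.0 | 1.7 | 25.0 |
| Thursday's | 15.0 | 4.0 | 30.6 |
| Thursday's | 25.0 | 6.0 | 38.7 |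
| Thursday's | 40.0 | 10.7 | 45.4 |
| Wednesday's | 3.00 | 0.1 | 13.2 |
| Wednesday's | 5.00 | 0 | 17.9 |
| Wednesday's | 8.00 | 2.5 | 28.5 |
| Wednesday's | 12.0 | 4.1 | 36.3 |
| Wednesday's | 15.0 | 4.4 | 39.6 |
| Wednesday's | 25.0 | 7.9 | 48.5 |
| Wednesday's | 40.0 | 10.6 | 56.8 |

(readings scatter by 1 percentage point)

* ratio of isomer of the product to target at 30 min
* ratio of isomer of the product to target at 40 h
* which of isomer of the product and target there is more of at 40 h



At 25.0 h, r reads 0.155 with 7 mM of catalyst and 0.163 with 11 mM. These readings show no effect of catalyst beyond the scatter. The first way therefore draws a line through zero, r = g·t, with g = 0.00636 h⁻¹: the drift, the ratio gained per hour. It goes unchanged to the flask with 5.0 mM.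

The second way uses the 40.0 h isomer readings. This way is a working assumption, not a finding: it supposes that isomer grows at k times the target present, with k a pseudo-first-order constant, so that r = k·t·m, where m is mean target up to t over target at t. Taking the 15.0 h reading as the mean over a run gives k = 0.00772 h⁻¹, and Thursday's run gives m = 0.674. While target climbs straight from zero, its mean is half its end, so m is taken as that at the earlier times below.

| time | line | mean of target | readings, Thursday's and Wednesday's |
|---|---|---|---|
| 30 min | 0.00318 | 0.00193 | none |
| 15.0 h | 0.0954 | 0.0579 | 0.131, 0.111 |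
| 40 h | 0.254 | 0.208 | used for k |

At 40 h the two ways lie close, from different readings, and both put target well ahead. Early they part. The 15.0 h isomer readings entered neither way, and they lie nearer the line than the mean. The mean way cheats, so the line is kept.

The forecast gave 0.0022 and 0.22, with target ahead, reasoning that “the isomer comes mainly from the target, in sequence”.

The flask gives 0.00284 and 0.236, with target ahead at 35.4 % against 8.35 %.

    catalyst + other conformer → catalyst + isomer of the product (k = 5.29 × 10⁻⁴ M⁻¹ s⁻¹)
    substrate + target → side product (k = 1.05 × 10⁻⁴ M⁻¹ s⁻¹)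
    substrate + catalyst → catalyst + target (k = 0.00130 M⁻¹ s⁻¹)
    substrate ⇌ other conformer (K = 1.59, k = 7.73 × 10⁻⁶ s⁻¹)

In this flask at 40 h, substrate passes to target at 0.84 of its forward rate to other conformer, and catalyst multiplies both the step to target and the step to isomer. Other conformer has a half-life of 73 h toward isomer, longer than the 30 h of substrate toward target.

For a neighbour flask with 0.0020 M of catalyst, the drift again gives 0.00318 and 0.254. That flask computes 0.00284 and 0.248.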